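A fraction per minute is the unit to start from: the solid monomer of the north-east run falls to 19.0% in 80.0 min, which read as first-order loss is κ = 0.0208 min⁻¹, and the north run gives 0.0220 min⁻¹.

| flask | solid monomer | protic impurity | initiator | remark | time |
|---|---|---|---|---|---|
| north-east | 1 M | 0.020 M | 0.25 mol% | run made earlier |  |
| north | 1 M | 0.020 M | 0.38 mol% | run made earlier |  |
| flask | 1.0 M | 0.0200 M | 0.5 mol% |  | 1.5 h |

| run | time / min | monomer in chains / % | solid monomer / % |
|---|---|---|---|
| north-east | 15.0 | 3.1 | 75.6 |
| north-east | 40.0 | 9.3 | 46.5 |
| north-east | 80.0 | 14.3 | 19.0 |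
| north-east | 120 | 16.6 | 5.7 |
| north | 25.0 | 7.6 | 61.7 |
| north | 50.0 | 14.9 | 35.7 |
| north | 80.0 | 17.9 | 17.2 |
| north | 120 | 18.7 | 3.4 |

(readings scatter by 0.5 percentage points)

- how much monomer in chains there is at 1.5 h, in percent of the solid monomer charged
- the change that raises the amount of monomer in chains at 1.5 h, in percent of the solid monomer charged most ("none" if none brings more than 2 percentage points) (ash / elm / none)
- amount of monomer in chains at 1.5 h, in percent of the solid monomer charged, after elm

Two chemists dispute this flask. The first holds that dissolving is the rate-limiting step and that chains are a fixed share of what has dissolved: 17.7% in the north-east run and 21.6% in the north run at 80.0 min. On that view, doubling the dissolving coefficient multiplies the dissolved fraction at 1.5 h by 1.15, and chains with it.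

The second answers that from 80.0 min to 120 min the north run gained 0.8 percentage points of chains while the solid lost 14 points, less than a fixed share gives, so the active centres die.

My own reckoning takes the middle of the forecast's 20–30 min lifetime, τ = 25.0 min, shorter than the dissolving time 1/κ of 48.1 min. Integrating the dissolved fraction, 1 − e^(−κt), times the surviving centres, e^(−t/τ), with s = 1/τ + κ = 0.0608 min⁻¹, gives

W(t) = [τ(1 − e^(−t/τ)) − (1 − e^(−st))/s] / (τ − 1/s).

At 1.5 h this is 92.8%, the share of the final chains then present, the overlap W. Doubling κ raises the final chains by a factor 1.49 in my reckoning, a little above the forecast's 1.45.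

The forecast sides with the second chemist: 19.8%, ash as the best change, and 28.5% after elm. Its ground: "The yield is limited by how much monomer is dissolved while centres live".

The flask gives 20.7%, with ash the best change at 15 points against 11 points for elm, and 32.1% after elm. That is a factor 1.55, more than the first chemist's, so the second side stands.

    solid monomer ⇌ free monomer, rate k1*(cs1 - [free monomer]) while solid is left; crystals form when [free monomer] > cs1 (solubility = 0.860 M, k = 3.60 × 10⁻⁴ s⁻¹)
    free monomer + initiating radical → growing radical + monomer in chains (k = 2.40 × 10⁵ L mol⁻¹ s⁻¹)
    initiator → 2 initiating radical (k = 0.00140 s⁻¹)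
    free monomer + growing radical → monomer in chains + growing radical, rate k4*[growing radical]*[free monomer] (k = 7500 L mol⁻¹ s⁻¹)
    2 growing radical → dead chain (k = 1.00 × 10⁹ L mol⁻¹ s⁻¹)
    protic impurity + free monomer → quenched substrate (k = 0.0720 L mol⁻¹ s⁻¹)

The asked time is ten times the initiator's half-life of 0.14 h by its own path, and 0.052% of the initiator is left at 1.50 h. Free monomer, with each step taken net, then forms 7.41 times faster than it is taken away, and 66.4% of it stands in the flask. Against 22.1% after 15.0 h, this flask has 93.7% of its final chains at 1.5 h, beside W of 92.8%. The first chemist's share in this flask is 13.9% at 0.150 h, 24.4% at 0.750 h and 23.2% at 1.50 h, so it is not fixed.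

For the flask stopped at 40 min, W gives 57.9%, hence 12.8% of monomer in chains. The computed result for that flask is 13.3%.

(The numbers in the tables were generated by integration on assumed constants; noise was put on by code.)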